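**Retrosynthetic overview**
1. The cyclohexenone is the only ring of the target and is closed last, by ring-closing metathesis of an acyclic allyl carbinol that carries a vinyl ketone arm and the linoleoyl-methyl arm.
2. Key disconnection: ring C1–C6, a C(=O)–CH2 bond. The carbonyl carbon is the nucleophile (acryloyl anion = 1-lithio-1-methoxyallene) and an epoxide CH2 is the electrophile.
3. The side-chain C(=O)–CH2 bond is cut with the same reversed polarity. The linoleoyl anion is a 2-lithio-1,3-dithiane made from methyl linoleate.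
4. Both anions are joined in one flask to (R)-2-allyl-2-(chloromethyl)oxirane (open, re-close on CH2Cl, open again). Its C–O bond becomes the carbinol C–O bond.
5. That oxirane comes from Sharpless epoxidation of 2-methylidenepent-4-en-1-ol, made from propargyl alcohol and allylmagnesium bromide. Ring order: oxirane, relocated oxirane, cyclohexenone.

Assumption: the stereocentre in the given SMILES reads as (S); 1-methoxyallene, allylmagnesium bromide solution and methyl linoleate are bought.

Step 1
Reactants: 1 prop-2-yn-1-ol, 2 allylmagnesium bromide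
Product: 4 2-methylidenepent-4-en-1-ol, via alkenylmagnesium alkoxide 3 (not isolated)
Conditions: 2 (2.5 equiv, Et2O), CuI (10 mol%), Et2O/THF, 0 → 23 °C, 12 h; then H2O, 0 °C
Reagents that add atoms: none
Why: Copper-catalysed anti-carbomagnesiation of the propargylic magnesium alkoxide (Duboudin–Jousseaume reaction) puts the allyl group on the internal alkyne carbon through a five-membered chelate, and protonolysis leaves the 2-substituted allylic alcohol; no stereocentre is made.

Step 2
Reactants: 4 2-methylidenepent-4-en-1-ol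
Product: 5 [(2S)-2-(prop-2-en-1-yl)oxiran-2-yl]methanol
Conditions: Ti(OiPr)4 (10 mol%), L-(+)-diisopropyl tartrate (12 mol%), tBuOOH (2 equiv, decane), 4 Å MS, CH2Cl2, −20 °C
Reagents that add atoms: tert-butyl hydroperoxide, CC(C)(C)OO
Why: Katsuki–Sharpless asymmetric epoxidation is hydroxyl-directed, so only the allylic 1,1-disubstituted alkene reacts, and the L-(+)-tartrate delivers oxygen to the same face as in allyl alcohol → (S)-glycidol and methallyl alcohol → (S)-2-methylglycidol (about 90–95% ee expected), which sets the only stereocentre of the target.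

Step 3
Reactants: 5 [(2S)-2-(prop-2-en-1-yl)oxiran-2-yl]methanol
Product: 6 (2R)-2-(chloromethyl)-2-(prop-2-en-1-yl)oxirane
Conditions: PPh3 (1.3 equiv), CCl4, NaHCO3 (0.2 equiv), reflux, 4 h
Reagents that add atoms: tetrachloromethane, ClC(Cl)(Cl)Cl
Why: Appel chlorination replaces the primary OH under buffered, near-neutral conditions without touching the quaternary epoxide carbon (S becomes R only through CIP priorities) and installs a leaving group that organolithiums ignore at low temperature.

Step 4
Reactants: 7 methyl linoleate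
Product: 9 2-[(8Z,11Z)-heptadeca-8,11-dien-1-yl]-1,3-dithiane, via (9Z,12Z)-octadeca-9,12-dienal 8 (not isolated)
Conditions: iBu2AlH (1.05 equiv), CH2Cl2, −78 °C, 1 h; then HS(CH2)3SH (1.2 equiv), BF3·OEt2 (2.5 equiv), −78 → 0 °C; aqueous work-up
Reagents that add atoms: propane-1,3-dithiol, SCCCS
Why: Ester reduction that stops at the aldehyde oxidation level at −78 °C, followed in the same flask by BF3-promoted thioacetalisation, gives the Corey–Seebach acyl anion precursor, and neither reagent touches the isolated Z-alkenes.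

Step 5
Reactants: 10 1-methoxyallene, 6 (2R)-2-(chloromethyl)-2-(prop-2-en-1-yl)oxirane, 9 2-[(8Z,11Z)-heptadeca-8,11-dien-1-yl]-1,3-dithiane
Product: 16 (5R)-5-({2-[(8Z,11Z)-heptadeca-8,11-dien-1-yl]-1,3-dithian-2-yl}methyl)-5-hydroxyocta-1,7-dien-3-one, via 1-lithio-1-methoxyallene 11 (not isolated), via lithium chlorohydrin alkoxide 12 (not isolated), via relocated epoxide 13 (not isolated), via lithiated dithiane 14 (not isolated), via allenyl ether carbinol 15 (not isolated)
Conditions: (a) 10, nBuLi (1.0 equiv each), THF, −40 °C, 20 min; 6 (1.0 equiv), −78 → 23 °C, 3 h; (b) separately 9, tBuLi (1.1 equiv each), THF/HMPA 9:1, −78 °C, 10 min; solution (a) added by cannula, −78 → −10 °C, 3 h; (c) 1 M HCl, THF, 0 °C, 30 min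
Reagents that add atoms: water, O
Why: Three-component linchpin coupling of the Smith epichlorohydrin type run with two different acyl anion equivalents: the acryloyl anion equivalent 11 (lithiated alkoxyallene) opens the inductively activated epoxide at its CH2 and ignores the neopentyl-type C–Cl, alkoxide 12 closes to the relocated epoxide 13, the Corey–Seebach linoleoyl anion equivalent 14 (metalated within minutes under Williams–Smith conditions, faster than the doubly allylic CH2) opens 13 at its CH2, and the acid quench hydrolyses the allenyl ether to the vinyl ketone, all without breaking the C–O bond of the stereocentre.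

Step 6
Reactants: 16 (5R)-5-({2-[(8Z,11Z)-heptadeca-8,11-dien-1-yl]-1,3-dithian-2-yl}methyl)-5-hydroxyocta-1,7-dien-3-one
Product: 17 (5S,15Z,18Z)-5-hydroxy-5-(prop-2-en-1-yl)tetracosa-1,15,18-triene-3,7-dione
Conditions: PhI(OCOCF3)2 (1.5 equiv), MeCN/H2O 9:1, 0 °C, 10 min; aq. NaHCO3 work-up
Reagents that add atoms: water, O
Why: Stork–Zhao oxidative dithiane hydrolysis is over in minutes at 0 °C, releases no free thiol that could add to the vinyl ketone, and outruns any reaction of the unactivated alkenes or the tertiary carbinol (R becomes S only through CIP priorities).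

Step 7
Reactants: 17 (5S,15Z,18Z)-5-hydroxy-5-(prop-2-en-1-yl)tetracosa-1,15,18-triene-3,7-dione
Product: 18 (5S)-5-hydroxy-5-[(10Z,13Z)-2-oxononadeca-10,13-dien-1-yl]cyclohex-2-en-1-one
Conditions: second-generation Hoveyda–Grubbs catalyst RuCl2(H2IMes)(=CH-C6H4-2-OiPr) (3 mol%), 1,4-benzoquinone (10 mol%), CH2Cl2 (1 mM), 40 °C, 1–2 h; ethyl vinyl ether quench
Reagents that add atoms: none
Why: Ring-closing metathesis of the two terminal alkenes to a six-membered enone is much faster at 1 mM than any intermolecular or macrocyclic engagement of the internal Z-alkenes, benzoquinone suppresses ruthenium hydride isomerisation of the skipped diene, and the neutral medium spares the dehydration-prone β-hydroxy ketone; the stereocentre is not involved.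

**Compound list**
1 | prop-2-yn-1-ol (propargyl alcohol) | C#CCO | starting material
2 | allylmagnesium bromide | C=CC[Mg]Br | starting material
3 | [(1Z)-2-{[(bromomagnesio)oxy]methyl}penta-1,4-dien-1-yl]magnesium bromide | C=CC/C(CO[Mg]Br)=C/[Mg]Br | intermediate
4 | 2-methylidenepent-4-en-1-ol | C=CCC(=C)CO | intermediate
5 | [(2S)-2-(prop-2-en-1-yl)oxiran-2-yl]methanol | OC[C@@]1(CC=C)CO1 | intermediate
6 | (2R)-2-(chloromethyl)-2-(prop-2-en-1-yl)oxirane | ClC[C@@]1(CC=C)CO1 | intermediate
7 | methyl (9Z,12Z)-octadeca-9,12-dienoate (methyl linoleate) | CCCCC/C=C\C/C=C\CCCCCCCC(=O)OC | starting material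
8 | (9Z,12Z)-octadeca-9,12-dienal | CCCCC/C=C\C/C=C\CCCCCCCC=O | intermediate
9 | 2-[(8Z,11Z)-heptadeca-8,11-dien-1-yl]-1,3-dithiane | CCCCC/C=C\C/C=C\CCCCCCCC1SCCCS1 | intermediate
10 | 1-methoxypropa-1,2-diene (1-methoxyallene) | COC=C=C | starting material
11 | (1-methoxypropa-1,2-dien-1-yl)lithium | [Li]C(OC)=C=C | intermediate
12 | lithium (4R)-4-(chloromethyl)-6-methoxyocta-1,6,7-trien-4-olate | C=C=C(OC)C[C@]([O-])(CC=C)CCl.[Li+] | intermediate
13 | (2R)-2-(2-methoxybuta-2,3-dien-1-yl)-2-(prop-2-en-1-yl)oxirane | C=C=C(OC)C[C@]1(CC=C)CO1 | intermediate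
14 | {2-[(8Z,11Z)-heptadeca-8,11-dien-1-yl]-1,3-dithian-2-yl}lithium | CCCCC/C=C\C/C=C\CCCCCCCC1([Li])SCCCS1 | intermediate
15 | (4R)-4-({2-[(8Z,11Z)-heptadeca-8,11-dien-1-yl]-1,3-dithian-2-yl}methyl)-6-methoxyocta-1,6,7-trien-4-ol | CCCCC/C=C\C/C=C\CCCCCCCC1(SCCCS1)C[C@@](O)(CC=C)CC(OC)=C=C | intermediate
16 | (5R)-5-({2-[(8Z,11Z)-heptadeca-8,11-dien-1-yl]-1,3-dithian-2-yl}methyl)-5-hydroxyocta-1,7-dien-3-one | CCCCC/C=C\C/C=C\CCCCCCCC1(SCCCS1)C[C@@](O)(CC=C)CC(=O)C=C | intermediate
17 | (5S,15Z,18Z)-5-hydroxy-5-(prop-2-en-1-yl)tetracosa-1,15,18-triene-3,7-dione | CCCCC/C=C\C/C=C\CCCCCCCC(=O)C[C@@](O)(CC=C)CC(=O)C=C | intermediate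
18 | (5S)-5-hydroxy-5-[(10Z,13Z)-2-oxononadeca-10,13-dien-1-yl]cyclohex-2-en-1-one | CCCCC/C=C\C/C=C\CCCCCCCC(=O)C[C@@]1(O)CC=CC(=O)C1 | target

Total step count: 7. Longest linear sequence: 6 (steps 1, 2, 3, 5, 6, 7).

**Steps most likely to fail (5, then 7, then 3), each with a fallback**

**Step 5.** The base may attack the doubly allylic CH2 of 9, or the tertiary carbanion 14 may be too hindered for 13.
- The fallback sets out from 13, made as in part (a) of step 5 but isolated by distillation, and comes back at 16.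
- It moves the bond that is made to the other side of the side-chain carbonyl, so no diene is present when a base is used.
- Commercial linoleoyl chloride is converted with the sodium salt of 1-hydroxypyridine-2-thione into the Barton ester 1-{[(9Z,12Z)-octadeca-9,12-dienoyl]oxy}pyridine-2(1H)-thione F1.
- Visible light and CHI3 turn this ester into (6Z,9Z)-17-iodoheptadeca-6,9-diene F2.
- Commercial 2-(trimethylsilyl)-1,3-dithiane is lithiated (nBuLi, Et2O, −20 °C) and opens 13.
- HMPA then triggers the 1,4-Brook shift of silicon onto the new alkoxide, and the relocated dithiane anion is alkylated by the iodide.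
- The product is {[(4R)-4-({2-[(8Z,11Z)-heptadeca-8,11-dien-1-yl]-1,3-dithian-2-yl}methyl)-6-methoxyocta-1,6,7-trien-4-yl]oxy}trimethylsilane F3.
- The same 1 M HCl quench removes the silyl group and the allenyl ether and gives 16.

**Step 7.** The second-generation catalyst may scramble or isomerise the skipped Z,Z-diene.
- The fallback sets out from 17 and comes back at 18. It is a redox detour that allows a catalyst unable to touch 1,2-disubstituted alkenes.
- NaBH4/CeCl3·7H2O (MeOH, −20 °C) reduces both ketones in 1,2 fashion to (5S,15Z,18Z)-5-(prop-2-en-1-yl)tetracosa-1,15,18-triene-3,5,7-triol F4. This is an epimer mixture at the two new carbinols, which does not matter.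
- The first-generation Grubbs catalyst RuCl2(PCy3)2(=CHPh) (CH2Cl2, 40 °C) closes the allylic alcohol onto the allyl group. This gives (1S)-1-[(10Z,13Z)-2-hydroxynonadeca-10,13-dien-1-yl]cyclohex-4-ene-1,3-diol F5.
- Dess–Martin periodinane with NaHCO3 (CH2Cl2, 0 °C) oxidises both secondary carbinols, leaves the tertiary one alone and gives 18.

**Step 3.** Chloride may open the acid-sensitive 2,2-disubstituted epoxide, and the relay in step 5 depends on a clean epoxy chloride.
- The fallback sets out from 4 and comes back at 13. It replaces the open and re-close relay by a direct substitution.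
- Epoxidation of 4 with D-(−)-diisopropyl tartrate gives [(2R)-2-(prop-2-en-1-yl)oxiran-2-yl]methanol F6.
- Tf2O and 2,6-lutidine (CH2Cl2, −78 °C) give [(2S)-2-(prop-2-en-1-yl)oxiran-2-yl]methyl trifluoromethanesulfonate F7.
- 11 displaces the triflate at −78 °C; plain sp3 alkylation is its best-documented reaction.
- The original epoxide stays in place. Because the two CH2 arms have swapped roles, the antipodal epoxy alcohol leads to the same 13.

**Further compounds**
F1 | step 5 | 1-{[(9Z,12Z)-octadeca-9,12-dienoyl]oxy}pyridine-2(1H)-thione | CCCCC/C=C\C/C=C\CCCCCCCC(=O)ON1C=CC=CC1=S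
F2 | step 5 | (6Z,9Z)-17-iodoheptadeca-6,9-diene | CCCCC/C=C\C/C=C\CCCCCCCI
F3 | step 5 | {[(4R)-4-({2-[(8Z,11Z)-heptadeca-8,11-dien-1-yl]-1,3-dithian-2-yl}methyl)-6-methoxyocta-1,6,7-trien-4-yl]oxy}trimethylsilane | CCCCC/C=C\C/C=C\CCCCCCCC1(SCCCS1)C[C@@](O[Si](C)(C)C)(CC=C)CC(OC)=C=C
F4 | step 7 | (5S,15Z,18Z)-5-(prop-2-en-1-yl)tetracosa-1,15,18-triene-3,5,7-triol | CCCCC/C=C\C/C=C\CCCCCCCC(O)C[C@@](O)(CC=C)CC(O)C=C
F5 | step 7 | (1S)-1-[(10Z,13Z)-2-hydroxynonadeca-10,13-dien-1-yl]cyclohex-4-ene-1,3-diol | CCCCC/C=C\C/C=C\CCCCCCCC(O)C[C@@]1(O)CC=CC(O)C1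
F6 | step 3 | [(2R)-2-(prop-2-en-1-yl)oxiran-2-yl]methanol | OC[C@]1(CC=C)CO1
F7 | step 3 | [(2S)-2-(prop-2-en-1-yl)oxiran-2-yl]methyl trifluoromethanesulfonate | FC(F)(F)S(=O)(=O)OC[C@]1(CC=C)CO1
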